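**Strategy.** The carbocycle of the target, a 7-oxabicyclo[4.1.0]heptan-2-one, is cut at C2–C3 and C4–C5. C5–C6–C1(CH3)–C2(O) becomes an (E)-1-silyloxy-2-methylbutadiene and C3–C4 an (E)-enone whose acetyl group sits on C3 and whose C4 carries a 1-bromovinyl handle. One catalytic enantioselective Diels–Alder reaction closes the six-membered ring, sets the trans C3/C4 pair and leaves the C1=C6 alkene where the oxirane belongs. The feature exploited is the contiguous C2(=O)–C3(OAc)–C4(alkenyl) array next to the C1–C6 epoxide: the acetyl group steers regiochemistry and later becomes the C3 acetate by Baeyer–Villiger oxidation, while the C2 silyl ether relays stereochemistry to the epoxidation.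

Key step: step 4

Remark on numbering: target ring atoms are numbered as in the 7-oxabicyclo[4.1.0]heptane core (C1 methyl-bearing oxirane carbon, C2 ketone, C3 acetoxy carbon, C4 side-chain carbon, C5 CH2, C6 oxirane CH). The side chain is numbered as a hepta-1,5-dien-2-yl unit with its carbinol carbon as C3.

**Step 1**
Reactants: 1 acrolein
Product: 3 2-bromoprop-2-enal, via 2,3-dibromopropanal 2 (not isolated)
Conditions: Br2, CH2Cl2, −78 °C; then Et3N, −78 → 0 °C; used fresh
Reagents that add atoms: bromine, BrBr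
Why: Bromine adds across the enal C=C and Et3N then removes the acidic α-hydrogen with loss of the β-bromide (bromination–dehydrobromination) to leave the 2-bromo enal.

**Step 2**
Reactants: 3 2-bromoprop-2-enal; 4 1-(triphenylphosphoranylidene)propan-2-one
Product: 5 (3E)-5-bromohexa-3,5-dien-2-one
Conditions: CH2Cl2, 0 °C → rt
Reagents that add atoms: none
Why: Wittig olefination with the acyl-stabilised ylide takes the aldehyde carbonyl and is E-selective.

**Step 3**
Reactants: 6 (2E)-2-methylbut-2-enal (tiglic aldehyde)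
Product: 7 tert-butyl(dimethyl){[(1E)-2-methylbuta-1,3-dien-1-yl]oxy}silane
Conditions: TBSOTf, Et3N, Et2O, 0 °C → rt
Reagents that add atoms: tert-butyldimethylsilyl triflate, CC(C)(C)[Si](C)(C)OS(=O)(=O)C(F)(F)F
Why: O-silylation of the enal and γ-deprotonation from its s-trans conformer (vinylogous silyl enol ether formation) should give the 1E dienol ether, the geometry that can reach the reactive s-cis diene.

**Step 4**
Reactants: 5 (3E)-5-bromohexa-3,5-dien-2-one; 7 tert-butyl(dimethyl){[(1E)-2-methylbuta-1,3-dien-1-yl]oxy}silane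
Product: 8 1-[(1S,2S,6R)-6-(1-bromoethenyl)-2-{[tert-butyl(dimethyl)silyl]oxy}-3-methylcyclohex-3-en-1-yl]ethan-1-one
Conditions: pre-formed o-tolyl-oxazaborolidinium triflimide (20 mol %, enantiomer giving (1S,2S,6R)-8, from α,α-diphenylprolinol, tri-o-tolylboroxine and Tf2NH), 7 (1.5 equiv), CH2Cl2, −78 → −40 °C
Reagents that add atoms: none
Why: The enone, bound s-trans through its carbonyl oxygen to the cationic boron centre, reacts with the silyl dienol ether in a concerted, asynchronous normal-electron-demand [4+2] cycloaddition; the closest known reaction type is the oxazaborolidinium-catalysed enantioselective Diels–Alder reaction of acrylates and acyclic enones with silyloxy dienes. The cyclohexene ring is closed by an intermolecular suprafacial–suprafacial [4+2] cycloaddition that makes C1–C2 and C5–C6 of 8 (C3–C2 and C4–C5 of the target) together. Regiochemistry needs the oxygen-bearing diene terminus to join the acetyl-bearing carbon: the largest HOMO coefficient lies on the unsubstituted diene terminus and pairs with the enone β-carbon, and the 2-methyl group opposes this only weakly. The trans relation of C1 and C6 follows stereospecifically from the E dienophile, the cis relation of the C2 silyloxy and C1 acetyl groups from the endo position of the coordinated acetyl group together with the 1E diene geometry, and the absolute configuration (1S,6R) from the catalyst, whose aryl groups screen one face of the bound enone (the two catalyst enantiomers are equally accessible). Site selectivity for the α,β-alkene over the bromovinyl alkene is secured because only the former is the activated α,β-bond of the complexed carbonyl, whereas addition across the latter would have to build a quaternary C–Br centre.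

**Step 5**
Reactants: 8 1-[(1S,2S,6R)-6-(1-bromoethenyl)-2-{[tert-butyl(dimethyl)silyl]oxy}-3-methylcyclohex-3-en-1-yl]ethan-1-one
Product: 10 (1S,2S,3S,4R,6S)-4-(1-bromoethenyl)-2-{[tert-butyl(dimethyl)silyl]oxy}-1-methyl-7-oxabicyclo[4.1.0]heptan-3-yl acetate, via epoxy ketone 9 (not isolated)
Conditions: mCPBA (3.5 equiv), NaHCO3, CH2Cl2, 0 → 35 °C
Reagents that add atoms: 3-chloroperoxybenzoic acid (mCPBA), O=C(OO)c1cccc(Cl)c1
Why: Prilezhaev epoxidation of the electron-rich trisubstituted ring alkene comes first and takes the face anti to the pseudoaxial silyloxy group (held there by its cis relation to the equatorial acetyl group and by A(1,2) strain with the vinylic methyl), which puts the oxirane cis to the C4 substituent; the slower Baeyer–Villiger oxidation then moves the secondary ring carbon, in preference to methyl and with retention of configuration, onto oxygen to give the C3 acetate, while the electron-poor bromoalkene should not be attacked.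

**Step 6**
Reactants: 11 4-methylpent-3-en-1-ol
Product: 12 4-methylpent-3-enal
Conditions: Dess–Martin periodinane, NaHCO3, CH2Cl2, 0 °C; used at once
Reagents that add atoms: none
Why: Dess–Martin oxidation stops at the aldehyde under buffered, non-basic conditions that should not shift the β,γ-double bond into conjugation.

**Step 7**
Reactants: 10 (1S,2S,3S,4R,6S)-4-(1-bromoethenyl)-2-{[tert-butyl(dimethyl)silyl]oxy}-1-methyl-7-oxabicyclo[4.1.0]heptan-3-yl acetate; 12 4-methylpent-3-enal
Product: 13 (1S,2S,3S,4S,6S)-2-{[tert-butyl(dimethyl)silyl]oxy}-4-[(3S)-3-hydroxy-6-methylhepta-1,5-dien-2-yl]-1-methyl-7-oxabicyclo[4.1.0]heptan-3-yl acetate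
Conditions: CrCl2 (4 equiv), NiCl2 (cat.), N-[2-(4-isopropyl-4,5-dihydro-1,3-oxazol-2-yl)-6-methylphenyl]methanesulfonamide (single enantiomer, the antipode that the empirical model for 2-haloalkene couplings assigns to Re-face delivery), Et3N, THF, rt; then H2O
Reagents that add atoms: none
Why: Nozaki–Hiyama–Kishi coupling: zerovalent nickel (from NiCl2) inserts into the alkenyl C–Br bond, transmetalation gives an alkenyl species of trivalent chromium that adds chemoselectively to the aldehyde, and the chiral sulfonamide ligand on chromium directs attack to the Re face of 12, which sets the 3S carbinol centre; acetate, oxirane and silyl ether are inert to this nucleophile.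

**Step 8**
Reactants: 13 (1S,2S,3S,4S,6S)-2-{[tert-butyl(dimethyl)silyl]oxy}-4-[(3S)-3-hydroxy-6-methylhepta-1,5-dien-2-yl]-1-methyl-7-oxabicyclo[4.1.0]heptan-3-yl acetate; 14 angelic anhydride, (2Z)-2-methylbut-2-enoic anhydride
Product: 15 (3S)-2-[(1S,2S,3S,4S,6S)-3-(acetyloxy)-2-{[tert-butyl(dimethyl)silyl]oxy}-1-methyl-7-oxabicyclo[4.1.0]heptan-4-yl]-6-methylhepta-1,5-dien-3-yl (2Z)-2-methylbut-2-enoate
Conditions: LiN(SiMe3)2, THF, −78 °C; then 14, −78 → 0 °C
Reagents that add atoms: none
Why: O-acylation of the lithium alkoxide by the anhydride needs no nucleophilic catalyst, so the Z enoate should not isomerise to the tiglate, and the cis oxirane cannot be reached from the rear by the alkoxide on the same face.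

**Step 9**
Reactants: 15 (3S)-2-[(1S,2S,3S,4S,6S)-3-(acetyloxy)-2-{[tert-butyl(dimethyl)silyl]oxy}-1-methyl-7-oxabicyclo[4.1.0]heptan-4-yl]-6-methylhepta-1,5-dien-3-yl (2Z)-2-methylbut-2-enoate
Product: 16 (3S)-2-[(1R,2S,3S,4S,6S)-3-(acetyloxy)-2-hydroxy-1-methyl-7-oxabicyclo[4.1.0]heptan-4-yl]-6-methylhepta-1,5-dien-3-yl (2Z)-2-methylbut-2-enoate
Conditions: HF·pyridine, pyridine, THF, 0 °C → rt
Reagents that add atoms: none
Why: Fluoride-driven Si–O cleavage under buffered, mildly acidic conditions is chosen over basic fluoride to suppress acetyl migration from the C3 oxygen to the cis C2 hydroxyl and to spare both esters and the oxirane.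

**Step 10**
Reactants: 16 (3S)-2-[(1R,2S,3S,4S,6S)-3-(acetyloxy)-2-hydroxy-1-methyl-7-oxabicyclo[4.1.0]heptan-4-yl]-6-methylhepta-1,5-dien-3-yl (2Z)-2-methylbut-2-enoate
Product: 17 (3S)-2-[(1S,3S,4S,6S)-3-(acetyloxy)-1-methyl-2-oxo-7-oxabicyclo[4.1.0]heptan-4-yl]-6-methylhepta-1,5-dien-3-yl (2Z)-2-methylbut-2-enoate
Conditions: Dess–Martin periodinane, NaHCO3, CH2Cl2, 0 °C → rt
Reagents that add atoms: none
Why: Dess–Martin oxidation converts the secondary alcohol into the C2 ketone under neutral buffered conditions that should leave the oxirane, the alkenes and the C3 acetoxy centre (already equatorial and trans to C4) untouched.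

**Compound list**
1 | acrolein | C=CC=O | starting material
2 | 2,3-dibromopropanal | O=CC(Br)CBr | intermediate (not isolated)
3 | 2-bromoprop-2-enal | C=C(Br)C=O | intermediate
4 | 1-(triphenylphosphoranylidene)propan-2-one | CC(=O)C=P(c1ccccc1)(c1ccccc1)c1ccccc1 | starting material
5 | (3E)-5-bromohexa-3,5-dien-2-one | CC(=O)/C=C/C(Br)=C | intermediate
6 | (2E)-2-methylbut-2-enal | C/C=C(\C)C=O | starting material
7 | tert-butyl(dimethyl){[(1E)-2-methylbuta-1,3-dien-1-yl]oxy}silane | C=C/C(C)=C/O[Si](C)(C)C(C)(C)C | intermediate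
8 | 1-[(1S,2S,6R)-6-(1-bromoethenyl)-2-{[tert-butyl(dimethyl)silyl]oxy}-3-methylcyclohex-3-en-1-yl]ethan-1-one | CC(=O)[C@@H]1[C@H](O[Si](C)(C)C(C)(C)C)C(C)=CC[C@H]1C(Br)=C | intermediate
9 | 1-[(1S,2S,3S,4R,6S)-4-(1-bromoethenyl)-2-{[tert-butyl(dimethyl)silyl]oxy}-1-methyl-7-oxabicyclo[4.1.0]heptan-3-yl]ethan-1-one | CC(=O)[C@@H]1[C@H](O[Si](C)(C)C(C)(C)C)[C@@]2(C)O[C@H]2C[C@H]1C(Br)=C | intermediate (not isolated)
10 | (1S,2S,3S,4R,6S)-4-(1-bromoethenyl)-2-{[tert-butyl(dimethyl)silyl]oxy}-1-methyl-7-oxabicyclo[4.1.0]heptan-3-yl acetate | CC(=O)O[C@@H]1[C@H](O[Si](C)(C)C(C)(C)C)[C@@]2(C)O[C@H]2C[C@H]1C(Br)=C | intermediate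
11 | 4-methylpent-3-en-1-ol | CC(C)=CCCO | starting material
12 | 4-methylpent-3-enal | CC(C)=CCC=O | intermediate
13 | (1S,2S,3S,4S,6S)-2-{[tert-butyl(dimethyl)silyl]oxy}-4-[(3S)-3-hydroxy-6-methylhepta-1,5-dien-2-yl]-1-methyl-7-oxabicyclo[4.1.0]heptan-3-yl acetate | CC(=O)O[C@@H]1[C@H](O[Si](C)(C)C(C)(C)C)[C@@]2(C)O[C@H]2C[C@H]1C(=C)[C@@H](O)CC=C(C)C | intermediate
14 | angelic anhydride, (2Z)-2-methylbut-2-enoic anhydride | C/C=C(C)\C(=O)OC(=O)/C(C)=C\C | starting material
15 | (3S)-2-[(1S,2S,3S,4S,6S)-3-(acetyloxy)-2-{[tert-butyl(dimethyl)silyl]oxy}-1-methyl-7-oxabicyclo[4.1.0]heptan-4-yl]-6-methylhepta-1,5-dien-3-yl (2Z)-2-methylbut-2-enoate | CC(=O)O[C@@H]1[C@H](O[Si](C)(C)C(C)(C)C)[C@@]2(C)O[C@H]2C[C@H]1C(=C)[C@@H](OC(=O)/C(C)=C\C)CC=C(C)C | intermediate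
16 | (3S)-2-[(1R,2S,3S,4S,6S)-3-(acetyloxy)-2-hydroxy-1-methyl-7-oxabicyclo[4.1.0]heptan-4-yl]-6-methylhepta-1,5-dien-3-yl (2Z)-2-methylbut-2-enoate | CC(=O)O[C@@H]1[C@H](O)[C@@]2(C)O[C@H]2C[C@H]1C(=C)[C@@H](OC(=O)/C(C)=C\C)CC=C(C)C | intermediate
17 | (3S)-2-[(1S,3S,4S,6S)-3-(acetyloxy)-1-methyl-2-oxo-7-oxabicyclo[4.1.0]heptan-4-yl]-6-methylhepta-1,5-dien-3-yl (2Z)-2-methylbut-2-enoate | C=C([C@H](CC=C(C)C)OC(=O)/C(C)=C\C)[C@@H]1C[C@@H]2O[C@]2(C)C(=O)[C@H]1OC(C)=O | target

**Step count.** Total: 10 steps. Longest linear sequence: 8 steps (steps 1, 2, 4, 5, 7, 8, 9, 10).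

**Steps most likely to fail**

Step 4. The strongly acidic cationic boron catalyst may desilylate or oligomerise diene 7, or divert the reaction into a stepwise Mukaiyama–Michael path with loss of endo control and enantiocontrol. The fallback sets out from 5 and 7 and comes back at 13. The cycloaddition is run thermally without catalyst (toluene, BHT, 90 °C), which should give the racemic ortho-cis adduct, that is 8 together with its mirror image ent-8 F1. The racemate is taken through step 5, which passes through the mirror-image epoxy ketone ent-9 F2 (not isolated) and gives the mirror-image epoxy acetate ent-10 F3 beside 10. In step 7 the ligand-controlled, 3S-selective addition then turns the two ring enantiomers into diastereomers, 13 and the ring-enantiomeric 3S carbinol F4. These are separated by chromatography and 13 continues in step 8.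

Step 5. Oxygen insertion into the hindered β-silyloxy methyl ketone may be slow, so that the acid-labile oxirane stays long in peracid and carboxylic acid, and facial control of the epoxidation may be incomplete. The fallback sets out from 8 and comes back at 10 by reversing the order of the two oxidations. Baeyer–Villiger oxidation with Me3SiOOSiMe3 and catalytic Me3SiOTf (CH2Cl2, −40 °C), a reagent pair that oxidises ketones without epoxidising alkenes, should give the cyclohexenyl acetate F5. A short epoxidation of F5 with mCPBA and NaHCO3 at 0 °C, again anti to the silyloxy group, then gives 10.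

Step 7. Ligand control at the new carbinol centre may be insufficient, oxidative addition of the alkenyl bromide may be sluggish, and the β,γ-unsaturated aldehyde 12 may isomerise into conjugation before it is trapped. The fallback sets out from 10 and 12 and comes back at 13. A ligand-free coupling (CrCl2, NiCl2 cat., DMF, rt) gives 13 mixed with the 3R epimer of 13 F6. The mixture is oxidised (Dess–Martin periodinane, NaHCO3, CH2Cl2) to the single α-methylene ketone F7. Corey–Bakshi–Shibata reduction of F7 with the (R)-2-methyl-oxazaborolidine and catecholborane (toluene, −78 °C), in which the branched alkenyl group acts as the large substituent, should return 13 with the 3S configuration.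

**Further compounds**
F1 | step 4 | 1-[(1R,2R,6S)-6-(1-bromoethenyl)-2-{[tert-butyl(dimethyl)silyl]oxy}-3-methylcyclohex-3-en-1-yl]ethan-1-one (ent-8) | CC(=O)[C@H]1[C@@H](O[Si](C)(C)C(C)(C)C)C(C)=CC[C@@H]1C(Br)=C
F2 | step 4 | 1-[(1R,2R,3R,4S,6R)-4-(1-bromoethenyl)-2-{[tert-butyl(dimethyl)silyl]oxy}-1-methyl-7-oxabicyclo[4.1.0]heptan-3-yl]ethan-1-one (ent-9) | CC(=O)[C@H]1[C@@H](O[Si](C)(C)C(C)(C)C)[C@]2(C)O[C@@H]2C[C@@H]1C(Br)=C
F3 | step 4 | (1R,2R,3R,4S,6R)-4-(1-bromoethenyl)-2-{[tert-butyl(dimethyl)silyl]oxy}-1-methyl-7-oxabicyclo[4.1.0]heptan-3-yl acetate (ent-10) | CC(=O)O[C@H]1[C@@H](O[Si](C)(C)C(C)(C)C)[C@]2(C)O[C@@H]2C[C@@H]1C(Br)=C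
F4 | step 4 | (1R,2R,3R,4R,6R)-2-{[tert-butyl(dimethyl)silyl]oxy}-4-[(3S)-3-hydroxy-6-methylhepta-1,5-dien-2-yl]-1-methyl-7-oxabicyclo[4.1.0]heptan-3-yl acetate | CC(=O)O[C@H]1[C@@H](O[Si](C)(C)C(C)(C)C)[C@]2(C)O[C@@H]2C[C@@H]1C(=C)[C@@H](O)CC=C(C)C
F5 | step 5 | (1S,2R,6R)-6-(1-bromoethenyl)-2-{[tert-butyl(dimethyl)silyl]oxy}-3-methylcyclohex-3-en-1-yl acetate | CC(=O)O[C@@H]1[C@H](O[Si](C)(C)C(C)(C)C)C(C)=CC[C@H]1C(Br)=C
F6 | step 7 | (1S,2S,3S,4S,6S)-2-{[tert-butyl(dimethyl)silyl]oxy}-4-[(3R)-3-hydroxy-6-methylhepta-1,5-dien-2-yl]-1-methyl-7-oxabicyclo[4.1.0]heptan-3-yl acetate | CC(=O)O[C@@H]1[C@H](O[Si](C)(C)C(C)(C)C)[C@@]2(C)O[C@H]2C[C@H]1C(=C)[C@H](O)CC=C(C)C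
F7 | step 7 | (1S,2S,3S,4S,6S)-2-{[tert-butyl(dimethyl)silyl]oxy}-1-methyl-4-(6-methyl-3-oxohepta-1,5-dien-2-yl)-7-oxabicyclo[4.1.0]heptan-3-yl acetate | CC(=O)O[C@@H]1[C@H](O[Si](C)(C)C(C)(C)C)[C@@]2(C)O[C@H]2C[C@H]1C(=C)C(=O)CC=C(C)C
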